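The target is cut at the biaryl bond between ring E (phenoxy ring on dioxin ring D) and ring F (first ring of the triaryl ether F–G–H). Both carbons of this bond lie ortho to a diaryl ether oxygen (E-C1–O–D and F-C6–O–G) and carry only oxygen neighbours. The nitro group that activates fluoride displacement when these two ethers are made therefore sits exactly on E-C2 and F-C1 and is carried as a masked iodide. In the key step the arylzinc made from trimer iodide 30 undergoes Negishi coupling with pentamer iodide 22, joining the two fully built, permethylated halves; sixteen methyl ethers are cleaved last.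

Key step: step 20

Assumption: the E–F axis is drawn without configuration, so it is formed without control and the target is taken as drawn (no stereocentre).

Ring labels:
- A = terminal 3,5-dihydroxyphenoxy ring.
- B = dibenzofuran ring that carries O–A.
- C = ring shared by the furan and the dioxin.
- D = dioxin ring that carries O–E.
- E = phenoxy ring on D (C1 bears the ether oxygen, C2 the bond to F).
- F = ring bonded to E (C1 bonded to E, C6 bears the ether oxygen to G).
- G = middle ring of the triaryl ether.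
- H = terminal 2,4,6-trihydroxyphenoxy ring.

Dibenzodioxin locants used for 12–14 and F2–F4 are those of 12.

Step 1
Reactants: 1 1-fluoro-3,5-dimethoxybenzene
Product: 3 2-fluoro-4,6-dimethoxybenzaldehyde, via iminium salt 2 (not isolated)
Conditions: POCl3, DMF, 0 to 80 °C; then ice water
Reagents that add atoms: N,N-dimethylformamide, CN(C)C=O; water, O
Why: Vilsmeier–Haack formylation; the chloroiminium ion should attack C2 (para to one methoxy group, flanked by the small fluorine) rather than C4 between the two methoxy groups, and the minor 4-fluoro-2,6-dimethoxy isomer is removed by crystallisation.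

Step 2
Reactants: 3 2-fluoro-4,6-dimethoxybenzaldehyde
Product: 5 2-fluoro-4,6-dimethoxybenzene-1,3-dicarbaldehyde, via chloro ether 4 (not isolated)
Conditions: Cl2CHOMe, TiCl4, CH2Cl2, 0 °C to rt; then ice water
Reagents that add atoms: dichloromethyl methyl ether, COC(Cl)Cl; water, O
Why: Rieche formylation; the second formyl group should enter C3, again para to a methoxy group and next to fluorine, rather than C5 between two methoxy groups.

Step 3
Reactants: 1 1-fluoro-3,5-dimethoxybenzene
Product: 6 1-fluoro-3,5-dimethoxy-2-nitrobenzene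
Conditions: HNO3 (1 equiv), AcOH, 10 °C
Reagents that add atoms: nitric acid, O[N+](=O)[O-]
Why: Electrophilic aromatic nitration with the same site preference as step 1 (ortho to F, para to OMe); the 4-nitro isomer is separated.

Step 4
Reactants: 7 3-bromo-4-hydroxy-5-methoxybenzaldehyde (5-bromovanillin)
Product: 8 2,3-dibromo-4-hydroxy-5-methoxybenzaldehyde
Conditions: Br2, Fe powder (cat.), AcOH, rt to 50 °C
Reagents that add atoms: bromine, BrBr
Why: Electrophilic aromatic bromination at the free position para to the methoxy group, which places the second bromine on the future furan carbon of ring C.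

Step 5
Reactants: 8 2,3-dibromo-4-hydroxy-5-methoxybenzaldehyde; 5 2-fluoro-4,6-dimethoxybenzene-1,3-dicarbaldehyde
Product: 9 2-(2,3-dibromo-4-formyl-6-methoxyphenoxy)-4,6-dimethoxybenzene-1,3-dicarbaldehyde
Conditions: K2CO3, DMF, 80 °C
Reagents that add atoms: none
Why: SNAr; the fluorine of 5 is activated by two ortho formyl groups and should be displaced by the phenoxide of 8, fixing the ether between the central oxygenated carbons of rings C and D.

Step 6
Reactants: 9 trialdehyde from step 5
Product: 11 2-(2,3-dibromo-4-hydroxy-6-methoxyphenoxy)-4,6-dimethoxybenzene-1,3-diol, via triformate 10 (not isolated)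
Conditions: mCPBA (4.5 equiv), CH2Cl2, 0 °C to rt; then MeOH, Et3N (cat.), rt
Reagents that add atoms: 3-chloroperoxybenzoic acid, OOC(=O)c1cccc(Cl)c1
Why: Threefold Baeyer–Villiger (Dakin-type) oxidation; each formyl group is ortho or para to an ether oxygen, so the aryl group should migrate, and the formates are cleaved by methanolysis.

Step 7
Reactants: 11 triol from step 6
Product: 12 9-bromo-1,3,6-trimethoxydibenzo[b,e][1,4]dioxine-4,8-diol
Conditions: CuI (10 mol%), picolinic acid (20 mol%), K3PO4, DMSO (high dilution), 90 °C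
Reagents that add atoms: none
Why: Intramolecular Ullmann ether synthesis; the two ring D hydroxyls are equivalent and only the C–Br ortho to the ether bridge can close a six-membered ring, so one dibenzodioxin should form and the second bromine stays.

Step 8
Reactants: 12 dibenzodioxin diol; 3 2-fluoro-4,6-dimethoxybenzaldehyde
Product: 13 2-[(9-bromo-4-hydroxy-1,3,6-trimethoxydibenzo[b,e][1,4]dioxin-8-yl)oxy]-4,6-dimethoxybenzaldehyde
Conditions: 3 (1.05 equiv), K2CO3 (1.1 equiv), DMSO, 90 °C
Reagents that add atoms: none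
Why: Site-selective SNAr; with one equivalent of base the more acidic, less hindered 8-OH (ortho to Br) should be ionised and displace the fluoride ortho to the formyl group, while the 4-OH between two oxygen substituents stays free.

Step 9
Reactants: 13 aldehyde from step 8; 6 1-fluoro-3,5-dimethoxy-2-nitrobenzene
Product: 14 2-{[9-bromo-4-(3,5-dimethoxy-2-nitrophenoxy)-1,3,6-trimethoxydibenzo[b,e][1,4]dioxin-8-yl]oxy}-4,6-dimethoxybenzaldehyde
Conditions: 6 (1.5 equiv), K2CO3, DMF, 60 °C
Reagents that add atoms: none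
Why: SNAr; the hindered 4-phenoxide should displace the fluoride ortho to the nitro group, which puts the nitro group on E-C2.

Step 10
Reactants: 14 bromide from step 9
Product: 15 pentacyclic aldehyde (14 with a bond from C9 of the dibenzodioxin, the former C–Br, to C3 of the benzaldehyde ring; rings B–C now form a dibenzofuran)
Conditions: Pd(OAc)2 (10 mol%), PCy3·HBF4 (20 mol%), PivOH (30 mol%), K2CO3, DMA, 120 °C
Reagents that add atoms: none
Why: Intramolecular palladium-catalysed direct arylation (concerted metalation–deprotonation); after oxidative addition at C–Br the only free position ortho to the ether oxygen on ring B should be metalated, closing the furan, and the formyl C–H is not engaged under carbonate and pivalate.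

Step 11
Reactants: 15 pentacyclic aldehyde
Product: 17 pentacyclic phenol (15 with OH in place of CHO), via aryl formate 16 (not isolated)
Conditions: mCPBA (1.3 equiv), CH2Cl2, 0 °C to rt; then MeOH, Et3N (cat.), rt
Reagents that add atoms: 3-chloroperoxybenzoic acid, OOC(=O)c1cccc(Cl)c1
Why: Baeyer–Villiger oxidation of an aldehyde flanked by two oxygen substituents; amine-catalysed methanolysis frees the phenol without attack on the nitro-activated ether.

Step 12
Reactants: 17 pentacyclic phenol; 18 1-bromo-3,5-dimethoxybenzene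
Product: 19 pentamer nitro compound (17 with its OH converted to a 3,5-dimethoxyphenyl ether, ring A)
Conditions: 18 (5 equiv), CuI (20 mol%), picolinic acid (40 mol%), K3PO4, DMSO, 90 °C
Reagents that add atoms: none
Why: Ullmann diaryl ether coupling of a 2,6-disubstituted phenol with an unhindered aryl bromide; the nitro group is inert to copper and no other halide is present.

Step 13
Reactants: 19 pentamer nitro compound
Product: 20 pentamer aniline (19 with NH2 in place of NO2)
Conditions: H2 (1 atm), Pd/C (palladium on carbon), EtOAc–EtOH, rt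
Reagents that add atoms: none
Why: Catalytic hydrogenation of the nitro group; no halogen or benzyl group is present.

Step 14
Reactants: 20 pentamer aniline
Product: 22 pentamer iodide (19 with I in place of NO2), via diazonium tosylate 21 (not isolated)
Conditions: NaNO2, TsOH·H2O, MeCN–H2O, 0 °C; then KI, 0 °C to rt
Reagents that add atoms: potassium iodide, [K+].[I-]
Why: Sandmeyer-type iodination; diazotisation as the tosylate salt and displacement by iodide should put iodine on E-C2, and the electron-rich, hindered diazonium ion is a poor partner for azo coupling.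

Step 15
Reactants: 23 2,4,6-trimethoxyphenol; 3 2-fluoro-4,6-dimethoxybenzaldehyde
Product: 24 2,4-dimethoxy-6-(2,4,6-trimethoxyphenoxy)benzaldehyde
Conditions: K2CO3, DMSO, 100 °C, under N2
Reagents that add atoms: none
Why: SNAr of the phenoxide at the fluorine ortho to the formyl group; the methoxy groups are meta to the reacting carbon and do not deactivate it.

Step 16
Reactants: 24 aldehyde from step 15
Product: 26 2,4-dimethoxy-6-(2,4,6-trimethoxyphenoxy)phenol, via aryl formate 25 (not isolated)
Conditions: mCPBA (1.2 equiv), CH2Cl2, 0 °C to rt; then MeOH, Et3N (cat.), rt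
Reagents that add atoms: 3-chloroperoxybenzoic acid, OOC(=O)c1cccc(Cl)c1
Why: Baeyer–Villiger oxidation of the electron-rich aldehyde and methanolysis of the formate reveal the next phenol, the oxygen of the G–O–F ether.

Step 17
Reactants: 26 phenol from step 16; 6 1-fluoro-3,5-dimethoxy-2-nitrobenzene
Product: 27 1-[2,4-dimethoxy-6-(2,4,6-trimethoxyphenoxy)phenoxy]-3,5-dimethoxy-2-nitrobenzene
Conditions: 6 (1.3 equiv), K2CO3, DMF, 60 °C
Reagents that add atoms: none
Why: SNAr; the hindered phenoxide should displace the fluoride ortho to the nitro group, which puts the nitro group on F-C1.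

Step 18
Reactants: 27 trimer nitro compound
Product: 28 2-[2,4-dimethoxy-6-(2,4,6-trimethoxyphenoxy)phenoxy]-4,6-dimethoxyaniline
Conditions: H2 (1 atm), Pd/C (palladium on carbon), EtOAc–EtOH, rt
Reagents that add atoms: none
Why: Catalytic hydrogenation of the nitro group; only aryl ethers are present otherwise.

Step 19
Reactants: 28 trimer aniline
Product: 30 1-[2,4-dimethoxy-6-(2,4,6-trimethoxyphenoxy)phenoxy]-2-iodo-3,5-dimethoxybenzene, via diazonium tosylate 29 (not isolated)
Conditions: NaNO2, TsOH·H2O, MeCN–H2O, 0 °C; then KI, 0 °C to rt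
Reagents that add atoms: potassium iodide, [K+].[I-]
Why: Sandmeyer-type iodination as in step 14 should put iodine on F-C1.

Step 20
Reactants: 30 trimer iodide; 22 pentamer iodide
Product: 33 hexadeca-O-methyl ether of the target, via arylmagnesium chloride 31 (not isolated), via arylzinc chloride 32 (not isolated)
Conditions: 30 (1.5 equiv), iPrMgCl·LiCl, THF, 0 °C to rt; ZnCl2, THF; then 22, Pd2(dba)3 (5 mol%), RuPhos (2-dicyclohexylphosphino-2′,6′-diisopropoxybiphenyl, 12 mol%), THF–NMP, 70 °C
Reagents that add atoms: none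
Why: Iodine–magnesium exchange on 30, helped by the two flanking oxygens, and transmetalation with ZnCl2 give arylzinc 32; zerovalent palladium inserts into the C–I bond of 22, and transmetalation and reductive elimination form the E-C2–F-C1 bond. The closest known reaction type is the Negishi coupling to tetra-ortho-substituted biaryls with dialkylbiarylphosphine ligands, including 2,6-dialkoxyarylzinc reagents. No ring is closed and no stereocentre is formed; the axis forms without control. The step needs cross-coupling over homocoupling and bond formation at one carbon of each ring only; each partner carries a single iodine placed by the nitro-directed SNAr, and the zinc reagent is preformed and used in excess. The four ortho substituents are oxygen atoms that can turn their groups away from the axis, and all other functions are aryl ethers, inert to the Grignard reagent, the zinc reagent and the catalyst.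

Step 21
Reactants: 33 hexadeca-O-methyl ether
Product: 34 target
Conditions: BBr3 (48 equiv), CH2Cl2, −78 °C to rt; then MeOH, then H2O, 0 °C
Reagents that add atoms: none
Why: Lewis acid ether cleavage; BBr3 should cleave the sixteen aryl methyl ethers but not the diaryl ethers, the dibenzofuran or the dibenzodioxin, and the low temperature avoids acid-promoted cyclodehydration across the E–F axis.

Compound list
1 | 1-fluoro-3,5-dimethoxybenzene | COc1cc(F)cc(OC)c1 | starting material
2 | [(2-fluoro-4,6-dimethoxyphenyl)methylidene]dimethyliminium dichlorophosphate | C[N+](C)=Cc1c(F)cc(OC)cc1OC.[O-]P(=O)(Cl)Cl | intermediate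
3 | 2-fluoro-4,6-dimethoxybenzaldehyde | O=Cc1c(F)cc(OC)cc1OC | intermediate
4 | 3-[chloro(methoxy)methyl]-2-fluoro-4,6-dimethoxybenzaldehyde | COC(Cl)c1c(F)c(C=O)c(OC)cc1OC | intermediate
5 | 2-fluoro-4,6-dimethoxybenzene-1,3-dicarbaldehyde | O=Cc1c(F)c(C=O)c(OC)cc1OC | intermediate
6 | 1-fluoro-3,5-dimethoxy-2-nitrobenzene | COc1cc(F)c([N+](=O)[O-])c(OC)c1 | intermediate
7 | 3-bromo-4-hydroxy-5-methoxybenzaldehyde (5-bromovanillin) | COc1cc(C=O)cc(Br)c1O | starting material
8 | 2,3-dibromo-4-hydroxy-5-methoxybenzaldehyde | COc1cc(C=O)c(Br)c(Br)c1O | intermediate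
9 | 2-(2,3-dibromo-4-formyl-6-methoxyphenoxy)-4,6-dimethoxybenzene-1,3-dicarbaldehyde | COc1cc(C=O)c(Br)c(Br)c1Oc1c(C=O)c(OC)cc(OC)c1C=O | intermediate
10 | triformate of 11 (each CHO of 9 replaced by OCHO) | COc1cc(OC=O)c(Br)c(Br)c1Oc1c(OC=O)c(OC)cc(OC)c1OC=O | intermediate
11 | 2-(2,3-dibromo-4-hydroxy-6-methoxyphenoxy)-4,6-dimethoxybenzene-1,3-diol | COc1cc(O)c(Br)c(Br)c1Oc1c(O)c(OC)cc(OC)c1O | intermediate
12 | 9-bromo-1,3,6-trimethoxydibenzo[b,e][1,4]dioxine-4,8-diol | COc1cc(O)c(Br)c2c1Oc1c(O)c(OC)cc(OC)c1O2 | intermediate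
13 | 2-[(9-bromo-4-hydroxy-1,3,6-trimethoxydibenzo[b,e][1,4]dioxin-8-yl)oxy]-4,6-dimethoxybenzaldehyde | COc1cc(Oc3cc(OC)cc(OC)c3C=O)c(Br)c2c1Oc1c(O)c(OC)cc(OC)c1O2 | intermediate
14 | 2-{[9-bromo-4-(3,5-dimethoxy-2-nitrophenoxy)-1,3,6-trimethoxydibenzo[b,e][1,4]dioxin-8-yl]oxy}-4,6-dimethoxybenzaldehyde | COc1cc(Oc3cc(OC)cc(OC)c3C=O)c(Br)c2c1Oc1c(Oc3cc(OC)cc(OC)c3[N+](=O)[O-])c(OC)cc(OC)c1O2 | intermediate
15 | pentacyclic aldehyde: benzofuro-fused dibenzodioxin (rings B, C, D) with CHO on ring B next to the furan oxygen, five OMe and the 3,5-dimethoxy-2-nitrophenoxy ring E on ring D | COc1cc2oc3c(C=O)c(OC)cc(OC)c3c2c2c1Oc1c(Oc3cc(OC)cc(OC)c3[N+](=O)[O-])c(OC)cc(OC)c1O2 | intermediate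
16 | formate of 17 (15 with OCHO in place of CHO) | COc1cc2oc3c(OC=O)c(OC)cc(OC)c3c2c2c1Oc1c(Oc3cc(OC)cc(OC)c3[N+](=O)[O-])c(OC)cc(OC)c1O2 | intermediate
17 | pentacyclic phenol (15 with OH in place of CHO) | COc1cc2oc3c(O)c(OC)cc(OC)c3c2c2c1Oc1c(Oc3cc(OC)cc(OC)c3[N+](=O)[O-])c(OC)cc(OC)c1O2 | intermediate
18 | 1-bromo-3,5-dimethoxybenzene | COc1cc(Br)cc(OC)c1 | starting material
19 | pentamer nitro compound (17 with its OH converted to a 3,5-dimethoxyphenyl ether, ring A) | COc1cc2oc3c(Oc4cc(OC)cc(OC)c4)c(OC)cc(OC)c3c2c2c1Oc1c(Oc3cc(OC)cc(OC)c3[N+](=O)[O-])c(OC)cc(OC)c1O2 | intermediate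
20 | pentamer aniline (19 with NH2 in place of NO2) | COc1cc2oc3c(Oc4cc(OC)cc(OC)c4)c(OC)cc(OC)c3c2c2c1Oc1c(Oc3cc(OC)cc(OC)c3N)c(OC)cc(OC)c1O2 | intermediate
21 | pentamer diazonium tosylate (19 with N2+ in place of NO2) | COc1cc2oc3c(Oc4cc(OC)cc(OC)c4)c(OC)cc(OC)c3c2c2c1Oc1c(Oc3cc(OC)cc(OC)c3[N+]#N)c(OC)cc(OC)c1O2.Cc1ccc(cc1)S(=O)(=O)[O-] | intermediate
22 | pentamer iodide (19 with I in place of NO2, on E-C2) | COc1cc2oc3c(Oc4cc(OC)cc(OC)c4)c(OC)cc(OC)c3c2c2c1Oc1c(Oc3cc(OC)cc(OC)c3I)c(OC)cc(OC)c1O2 | intermediate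
23 | 2,4,6-trimethoxyphenol | COc1cc(OC)c(O)c(OC)c1 | starting material
24 | 2,4-dimethoxy-6-(2,4,6-trimethoxyphenoxy)benzaldehyde | COc1cc(OC)c(Oc2cc(OC)cc(OC)c2C=O)c(OC)c1 | intermediate
25 | 2,4-dimethoxy-6-(2,4,6-trimethoxyphenoxy)phenyl formate | COc1cc(OC)c(Oc2cc(OC)cc(OC)c2OC=O)c(OC)c1 | intermediate
26 | 2,4-dimethoxy-6-(2,4,6-trimethoxyphenoxy)phenol | COc1cc(OC)c(Oc2cc(OC)cc(OC)c2O)c(OC)c1 | intermediate
27 | 1-[2,4-dimethoxy-6-(2,4,6-trimethoxyphenoxy)phenoxy]-3,5-dimethoxy-2-nitrobenzene | COc1cc(OC)c(Oc2cc(OC)cc(OC)c2Oc2cc(OC)cc(OC)c2[N+](=O)[O-])c(OC)c1 | intermediate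
28 | 2-[2,4-dimethoxy-6-(2,4,6-trimethoxyphenoxy)phenoxy]-4,6-dimethoxyaniline | COc1cc(OC)c(Oc2cc(OC)cc(OC)c2Oc2cc(OC)cc(OC)c2N)c(OC)c1 | intermediate
29 | trimer diazonium tosylate (28 with N2+ in place of NH2) | COc1cc(OC)c(Oc2cc(OC)cc(OC)c2Oc2cc(OC)cc(OC)c2[N+]#N)c(OC)c1.Cc1ccc(cc1)S(=O)(=O)[O-] | intermediate
30 | 1-[2,4-dimethoxy-6-(2,4,6-trimethoxyphenoxy)phenoxy]-2-iodo-3,5-dimethoxybenzene (trimer iodide) | COc1cc(OC)c(Oc2cc(OC)cc(OC)c2Oc2cc(OC)cc(OC)c2I)c(OC)c1 | intermediate
31 | trimer arylmagnesium chloride (30 with MgCl in place of I) | COc1cc(OC)c(Oc2cc(OC)cc(OC)c2Oc2cc(OC)cc(OC)c2[Mg]Cl)c(OC)c1 | intermediate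
32 | trimer arylzinc chloride (30 with ZnCl in place of I) | COc1cc(OC)c(Oc2cc(OC)cc(OC)c2Oc2cc(OC)cc(OC)c2[Zn]Cl)c(OC)c1 | intermediate
33 | hexadeca-O-methyl ether of the target (22 and 30 joined at their iodine-bearing carbons) | COc1cc2oc3c(Oc4cc(OC)cc(OC)c4)c(OC)cc(OC)c3c2c2c1Oc1c(Oc3cc(OC)cc(OC)c3-c3c(OC)cc(OC)cc3Oc3c(OC)cc(OC)cc3Oc3c(OC)cc(OC)cc3OC)c(OC)cc(OC)c1O2 | intermediate
34 | CNP0192765.0 (33 with all sixteen OMe as OH) | Oc1cc2oc3c(Oc4cc(O)cc(O)c4)c(O)cc(O)c3c2c2c1Oc1c(Oc3cc(O)cc(O)c3-c3c(O)cc(O)cc3Oc3c(O)cc(O)cc3Oc3c(O)cc(O)cc3O)c(O)cc(O)c1O2 | target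

Total step count: 21.
Longest linear sequence: 14 steps (steps 1, 2, 5–14, 20, 21).

Steps most likely to fail

1. Step 20. Transmetalation and reductive elimination at a centre flanked by four oxygen substituents may be slower than protonation of the zinc reagent and reduction or homocoupling of iodide 22. The fallback sets out from 30. Iodine–magnesium exchange and quenching with 2-isopropoxy-4,4,5,5-tetramethyl-1,3,2-dioxaborolane give the isolable pinacol boronate of the trimer F1. Suzuki–Miyaura coupling of F1 with 22 (Pd(OAc)2, SPhos, anhydrous K3PO4, toluene, 100 °C) uses a purified, thermally stable nucleophile at higher temperature and comes back at 33.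

2. Step 8. Site selectivity may be lost: at the temperature needed both phenoxides are in equilibrium, so the hindered 4-OH or both hydroxyls may be etherified. The fallback sets out from 12 and reverses the order of the two ether formations with a protecting group. Methoxymethylation of the more acidic, less hindered 8-OH at low temperature (MOMCl, iPr2NEt, CH2Cl2, 0 °C) gives the 8-O-methoxymethyl ether F2. SNAr of its 4-OH with 6 (K2CO3, DMF, 60 °C) gives nitro ether F3. HCl in MeOH removes the acetal to give phenol F4. SNAr of F4 with 3 (K2CO3, DMSO, 90 °C) comes back at 14.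

3. Step 21. Cleavage of sixteen ethers may stop short and leave partly methylated material that cannot be separated from the very polar product; acid may also promote loss of water between the two hydroxyls ortho to the E–F axis, and the free polyphenol may oxidise during isolation. The fallback sets out from 33. Cleavage with AlCl3 and ethanethiol (CH2Cl2, 0 °C to rt) is followed directly by acetylation of the crude phenol (Ac2O, pyridine) to the hexadecaacetate F5, which can be chromatographed and, if under-cleaved, resubmitted. Hydrazine hydrate in MeOH–THF at 0 °C removes the acetates and comes back at 34.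

Further compounds
F1 | step 20 | 2-{2-[2,4-dimethoxy-6-(2,4,6-trimethoxyphenoxy)phenoxy]-4,6-dimethoxyphenyl}-4,4,5,5-tetramethyl-1,3,2-dioxaborolane | COc1cc(OC)c(Oc2cc(OC)cc(OC)c2Oc2cc(OC)cc(OC)c2B2OC(C)(C)C(C)(C)O2)c(OC)c1
F2 | step 8 | 9-bromo-1,3,6-trimethoxy-8-(methoxymethoxy)dibenzo[b,e][1,4]dioxin-4-ol | COc1cc(OCOC)c(Br)c2c1Oc1c(O)c(OC)cc(OC)c1O2
F3 | step 8 | 9-bromo-4-(3,5-dimethoxy-2-nitrophenoxy)-1,3,6-trimethoxy-8-(methoxymethoxy)dibenzo[b,e][1,4]dioxine | COc1cc(OCOC)c(Br)c2c1Oc1c(Oc3cc(OC)cc(OC)c3[N+](=O)[O-])c(OC)cc(OC)c1O2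
F4 | step 8 | 9-bromo-4-(3,5-dimethoxy-2-nitrophenoxy)-1,3,6-trimethoxydibenzo[b,e][1,4]dioxin-8-ol | COc1cc(O)c(Br)c2c1Oc1c(Oc3cc(OC)cc(OC)c3[N+](=O)[O-])c(OC)cc(OC)c1O2
F5 | step 21 | hexadecaacetate of 34 (every OH as OAc) | CC(=O)Oc1cc2oc3c(Oc4cc(OC(C)=O)cc(OC(C)=O)c4)c(OC(C)=O)cc(OC(C)=O)c3c2c2c1Oc1c(Oc3cc(OC(C)=O)cc(OC(C)=O)c3-c3c(OC(C)=O)cc(OC(C)=O)cc3Oc3c(OC(C)=O)cc(OC(C)=O)cc3Oc3c(OC(C)=O)cc(OC(C)=O)cc3OC(C)=O)c(OC(C)=O)cc(OC(C)=O)c1O2
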